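**Dicitrinone G: synthesis design around a shared dihydroresorcinol hub**

Numbering: 1H-isochromene numbering on the quinone methide half (C1, O2, C3, C4, C4a, C5–C8, C8a; carbocycle A, pyran B); primed numbers on the lactone half (arene C, lactone D). TBS = tert-butyldimethylsilyl, TMS = trimethylsilyl, isochroman-1-one = 3,4-dihydro-1H-isochromen-1-one.

## The problem

Dicitrinone G consists of two 3,4,5-trimethylisochromane units joined by a single methylene carbon between C7 and C7': a quinone methide half (rings A and B) and a dihydroisocoumarin half (rings C and D). Both carbocycles are fully substituted in the same order: the side-chain carbon on C4a, methyl on C5, oxygen on C6, the bridge on C7, oxygen on C8 and a one-carbon unit on C8a (C1H= in ring B, C1'=O in ring D). Substituting a preformed benzene would therefore mean placing six groups with regiocontrol. The four stereocentres are two identical trans-3,4-dimethyl (threo) pairs, (3R,4S) and (3'R,4'S); the pairs are too far apart to influence each other and must both come from one absolute source, and within a pair the carbinol centre can direct the methyl-bearing neighbour only while the chain is open. C4 and C4' become epimerisable whenever they stand α or γ to a carbonyl group, and a secondary carbinol next to an electron-rich arene can ionise with aryl participation under strong Lewis acids. The quinone methide adds water and other nucleophiles at C1 and is easily reduced, the lactone does not tolerate hard nucleophiles, and free resorcinols oxidise in basic air, so ring B has to be closed last. The feature that opens the key step is the pattern of ring A: oxygen at C6 and C8, C7 between them, methyl at C5, the stereopair on C4a and C8a still C–H. This is a 5-substituted cyclohexane-1,3-dione alkylated at its C2 and C4, and ring C shows the same pattern, so one dione can serve both halves.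

## Retrosynthesis

**Ring B last (30 ⇒ 28).** The C1–C8a and C1–O2 bonds are cut, removing the quinone methide and leaving bis-resorcinol alcohol 28. Cutting the bridge instead, with ring B in place, would expose the quinone methide to every later reagent. In 28 ring A has exactly one C–H (C8a) and ring C has none, so an orthoformate can formylate only there, and the carbinol then closes the pyran.

**Protecting groups and oxidation level of ring A (28 ⇒ 27 ⇒ 25).** 28 comes from 27 by cleavage of the two ring C methyl ethers and the silyl ether. 27 comes from 25 by dehydrogenation of a cyclohexane-1,3-dione. Keeping ring A as a dione until this point means C7 takes the bridge as the doubly activated carbon of a β-diketone and not as the most crowded position of a hexasubstituted arene. The forward reaction must remove hydrogen from the ring only and spare the bridge methylene.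

**The bridge (25 ⇒ 14 + 23).** The C7–CH2 bond is cut on the ring A side, giving dione 14 and lactone aldehyde 23. The opposite cut (CH2–C7') would require a nucleophilic, lactone-deactivated arene and an unstable 2-methylene dione. In 14 the carbon between the carbonyls is the only one that condenses with an aldehyde, so regiochemistry is settled by acidity. The forward step must reduce the condensation product before a second dione adds to it.

**Ring C and lactone D from the same dione (23 ⇒ 22 ⇒ 18 ⇒ 17 ⇒ 16 ⇒ 14).** The formyl carbon is removed from C7' (the only free position of 22), the lactone carbonyl from C8a' (carboxylation of the aryl bromide 18), the methyl ethers from oxygen, and ring C is traced back to 14 through resorcinol 16. An independent entry from an aryl halide and trans-2,3-epoxybutane was weighed. SN2 opening of that epoxide gives the erythro alcohol, which is the cis-3,4-dimethyl series, so an inversion at the carbinol would be needed and three different groups would still have to be placed on the arene. Using 14 for both halves means no second source of chirality is required and the dehydrogenation is rehearsed on a simple substrate. The forward sequence needs bromination ortho to the side chain and not between the methoxy groups.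

**The C5 methyl (14 ⇒ 12 ⇒ 11).** The C5–CH3 bond is cut, leading to enol ether 12 and then to symmetric dione 11. Because 11 is symmetric about the C4a–C7 axis, either carbonyl can be masked and the kinetic α'-enolate is alkylated next to the side chain in both cases. Placing the methyl on the enone instead would retard the conjugate addition, and methylating the arene later would face two equivalent positions.

**Ring A/C carbocycle (11 ⇒ 9 ⇒ 6 + 7).** Decarboxylation is reversed to keto ester 9, and in 9 the C4a–C8a and C7–C8 bonds are cut to give enone 6 and dimethyl malonate 7. This removes the ring and all its functionality in one operation and leaves an acyclic enone that carries the intact stereopair two bonds from the reacting carbon. The forward reaction must add malonate faster than base removes the γ-hydrogen of 6.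

**The stereopair (6 ⇒ 3 ⇒ 2 ⇒ 1).** The enone double bond is cut by Wittig logic to aldehyde 5 (from ester 3) and ylide 4. The C4 methyl is removed from 2 to leave commercial hydroxy ester 1, whose carbinol centre directs the alkylation to the anti (threo) product. All four stereocentres of 30 thus come from 1.

## Roads not taken

**Alternative 1:** The cut is C4a'–C8a' in ring C. An acyclic diketo-dioxinone A2 that already carries the finished ring A unit on C7' would be heated in an alcohol; the unmasked acylketene is trapped as the ester, and the C8a' carbon then condenses with the C4a' ketone to give resorcylate A1.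
- Merits: ring C arises fully substituted without any oxidant, the bridge is in place before the arene exists, and the ester on C8a' is already the lactone carbonyl.
- Weak points: A2 is a 1,3,5-tricarbonyl chain branched at C7' and C5' whose assembly needs two C-acylations of hindered enolates. Its C4' stereocentre is α to the C4a' ketone and sits under the very base that triggers the aldol step. The ring A unit must first be made by another route with its own stereopair.
- Comparison: this road is better on convergency and on the fate of the carboxyl carbon, which the chosen plan removes in step 5 and has to reintroduce in steps 11 and 16. The chosen plan sets against this that C4 is never α to a ketone, that one intermediate (14) feeds both halves, and that its carbon–carbon steps are alkylations of stable β-diketones.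

**Alternative 2:** The cut is the ring oxygen of lactone D. A flavin monooxygenase with dioxygen and a nicotinamide cofactor would insert oxygen between the carbonyl and the methyl-bearing α-carbon of indanone A4 to give lactone A3, which is the same compound as 22.
- Merits: A4 is short to make, its trans arrangement is the thermodynamic one, and an enzyme could resolve the racemate, so A3 might be reached in roughly a third of the steps the chosen plan needs for 22.
- Weak points: the required migration of the secondary alkyl carbon runs against the usual preference of an electron-rich aryl ketone. The substrate is a doubly ortho-substituted aryl ketone of uncertain fit. A resolution discards half the material. The road says nothing about ring A, whose stereopair would need a second source.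
- Comparison: for the lactone half alone it would be clearly shorter if a suitable enzyme existed. The chosen plan offers in return independence from enzyme discovery and one chiral-pool ester for all four stereocentres.

**Alternative 3:** The cuts are C6–C7, C8–C8a and C5–C6 of ring A. Irradiation of diazo enone A6 would give a vinylketene that adds to ynol ether A7 (which carries the complete lactone half); heating the cyclobutenone then gives phenol A5.
- Merits: ring A is born aromatic with the bridge attached, its two oxygens are differentiated, and no late dehydrogenation or arene substitution is needed.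
- Weak points: A7 is a benzylic, propargylic ynol ether prone to isomerisation and hydration. A6 requires diazo transfer next to a branched enone. The vinylketene is hindered at its vinyl carbon. The photochemical step limits scale. The lactone half must be complete beforehand, with its stereopair from a separate sequence.
- Comparison: this road is more convergent at the ring A stage and avoids the palladium-mediated dehydrogenation. The chosen plan sets against it ionic chemistry on robust intermediates and the double use of 14.

Key step: step 4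

Assumption: the target is drawn as its 6-hydroxy-8-oxo tautomer; the 6-oxo-8-hydroxy form is the same substance in prototropic equilibrium, and the last step delivers that equilibrium system.

## Route

Step 1
Reactants: 1 methyl (R)-3-hydroxybutanoate
Product: 2 methyl (2R,3R)-3-hydroxy-2-methylbutanoate
Conditions: LiN(i-Pr)2 (2.2 equiv), THF, −78 → −20 °C; MeI, DMPU, −78 → 0 °C
Reagents that add atoms: iodomethane CI
Why: Fráter–Seebach alkylation: the lithium alkoxide–enolate forms a six-membered chelate and MeI approaches the face opposite the C3 methyl group, which sets C2 anti to the carbinol (the threo pair of the target).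

Step 2
Reactants: 2 methyl (2R,3R)-3-hydroxy-2-methylbutanoate
Product: 3 methyl (2R,3R)-3-(tert-butyldimethylsilyloxy)-2-methylbutanoate
Conditions: TBSCl, imidazole, DMF, rt
Reagents that add atoms: tert-butyldimethylsilyl chloride CC(C)(C)[Si](C)(C)Cl
Why: Standard silylation of a secondary alcohol; the silyl ether blocks lactonisation and retro-aldol chemistry in the basic steps that follow.

Step 3
Reactants: 3 methyl (2R,3R)-3-(tert-butyldimethylsilyloxy)-2-methylbutanoate; 4 1-(triphenylphosphoranylidene)propan-2-one
Product: 6 (3E,5S,6R)-6-(tert-butyldimethylsilyloxy)-5-methylhept-3-en-2-one, via silyloxy aldehyde 5 (not isolated)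
Conditions: i-Bu2AlH (1.05 equiv), CH2Cl2, −78 °C; then MeOH, 4, −78 °C → rt
Reagents that add atoms: none
Why: One-pot partial reduction and Wittig olefination: the aluminium hemiacetal is stable at −78 °C and releases epimerisable aldehyde 5 only on warming in the presence of the stabilised ylide, which gives the E-enone.

Step 4
Reactants: 6 (3E,5S,6R)-6-(tert-butyldimethylsilyloxy)-5-methylhept-3-en-2-one; 7 dimethyl malonate
Product: 9 methyl 6-[(2S,3R)-3-(tert-butyldimethylsilyloxy)butan-2-yl]-2,4-dioxocyclohexane-1-carboxylate, via malonate Michael adduct 8 (not isolated)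
Conditions: 7 (1.5 equiv), NaOMe (0.2 equiv), MeOH, 0 °C → rt; then NaOMe (1.2 equiv), reflux; 1 M HCl to pH 3, 0 °C
Reagents that add atoms: none
Why: With catalytic NaOMe and excess 7 the base is present as the soft malonate anion, which adds to C4 of enone 6 (the future C4a–C8a bond) to give 8; after the full equivalent of NaOMe is added, the methyl ketone of 8 is enolised and its terminal carbon attacks one malonate ester carbonyl with loss of methoxide (the future C7–C8 bond), and the product leaves all equilibria as the stabilised β-diketone enolate. The closest known reaction type is the malonate Michael–Claisen (Dieckmann-type) synthesis of 5-substituted cyclohexane-1,3-diones from alk-3-en-2-ones. The single ring closes in a 6-(enolexo)-exo-trig mode, the only six-membered option, since attack of the malonate carbon on the ketone would give a four-membered ring. The two new ring stereocentres (C1 and C6 of 9) form without control and need none: C1 is lost with the carboxyl group in step 5, and C6 is no longer stereogenic in symmetric 11 and later becomes an arene carbon. The selectivity that matters is conjugate addition ahead of γ-deprotonation at C5 of 6, which would epimerise that centre or expel the silyloxy group; it is secured by the low basicity of the malonate-buffered medium at 0 °C and by the fact that the methine of 8 is no longer vinylogously acidic. No bond to the two stereocentres of the chain is made or broken.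

Step 5
Reactants: 9 methyl 6-[(2S,3R)-3-(tert-butyldimethylsilyloxy)butan-2-yl]-2,4-dioxocyclohexane-1-carboxylate
Product: 11 5-[(2S,3R)-3-(tert-butyldimethylsilyloxy)butan-2-yl]cyclohexane-1,3-dione, via dioxocyclohexanecarboxylic acid 10 (not isolated)
Conditions: 2 M NaOH, MeOH/H2O, 60 °C; then 1 M HCl to pH 3, 50 °C
Reagents that add atoms: none
Why: Saponification and decarboxylation of a β-keto acid, the usual completion of the Michael–Claisen dione synthesis; the hindered secondary silyl ether should survive aqueous base and brief exposure to pH 3, and the product is symmetric, so the ring carbon bearing the chain is not a stereocentre.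

Step 6
Reactants: 11 5-[(2S,3R)-3-(tert-butyldimethylsilyloxy)butan-2-yl]cyclohexane-1,3-dione
Product: 12 5-[(2S,3R)-3-(tert-butyldimethylsilyloxy)butan-2-yl]-3-methoxycyclohex-2-en-1-one (both C5 epimers)
Conditions: Me3SiCHN2, PhMe/MeOH, 0 °C → rt
Reagents that add atoms: (trimethylsilyl)diazomethane C[Si](C)(C)C=[N+]=[N-]
Why: O-Methylation of the acidic enol by diazomethane released in situ under neutral conditions; because 11 is symmetric only one constitution can form, and the two ring epimers converge later.

Step 7
Reactants: 12 5-[(2S,3R)-3-(tert-butyldimethylsilyloxy)butan-2-yl]-3-methoxycyclohex-2-en-1-one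
Product: 14 5-[(2S,3R)-3-(tert-butyldimethylsilyloxy)butan-2-yl]-4-methylcyclohexane-1,3-dione, via methylated enol ether 13 (not isolated)
Conditions: LiN(i-Pr)2 (1.2 equiv), THF, −78 °C; MeI, −78 → −20 °C; then 2 M NaOH, THF/H2O, 65 °C; 1 M HCl to pH 3, 0 °C
Reagents that add atoms: iodomethane CI; sodium hydroxide (aqueous, supplies the ring oxygen) [Na+].[OH-]
Why: Stork–Danheiser alkylation: kinetic deprotonation of the vinylogous ester occurs at the α'-carbon next to the side chain and MeI enters there (the future C5 and C5' methyl); hydroxide then cleaves the enol ether by addition–elimination, and the new ring stereocentres are irrelevant because they are erased on aromatisation.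

Step 8
Reactants: 14 5-[(2S,3R)-3-(tert-butyldimethylsilyloxy)butan-2-yl]-4-methylcyclohexane-1,3-dione
Product: 16 5-[(2S,3R)-3-(tert-butyldimethylsilyloxy)butan-2-yl]-4-methylbenzene-1,3-diol, via bis(trimethylsilyl) dienol ether 15 (not isolated)
Conditions: Me3SiOTf, Et3N, CH2Cl2, 0 °C; then Pd(OAc)2 (10 mol%), O2 (1 atm), DMSO, 40 °C; then 1 M HCl, THF, rt, 10 min
Reagents that add atoms: none
Why: Saegusa–Ito dehydrogenation in its aerobic catalytic form: divalent palladium attacks the terminal carbon of the silyl dienol ether, β-hydride elimination gives the keto tautomer of the resorcinol, and zerovalent palladium is reoxidised by O2; brief acid removes the aryl silyl ether and leaves the hindered TBS ether.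

Step 9
Reactants: 16 5-[(2S,3R)-3-(tert-butyldimethylsilyloxy)butan-2-yl]-4-methylbenzene-1,3-diol
Product: 17 tert-butyl{[(2R,3S)-3-(3,5-dimethoxy-2-methylphenyl)butan-2-yl]oxy}dimethylsilane
Conditions: MeI, K2CO3, acetone, reflux
Reagents that add atoms: iodomethane CI
Why: Williamson O-methylation of both phenols; the methyl ethers keep the ring C oxygens from adding to the dione in step 13 and survive bromination, aryllithium formation and TiCl4.

Step 10
Reactants: 17 tert-butyl{[(2R,3S)-3-(3,5-dimethoxy-2-methylphenyl)butan-2-yl]oxy}dimethylsilane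
Product: 18 {[(2R,3S)-3-(2-bromo-3,5-dimethoxy-6-methylphenyl)butan-2-yl]oxy}(tert-butyl)dimethylsilane
Conditions: NBS, MeCN, 0 °C
Reagents that add atoms: N-bromosuccinimide O=C1CCC(=O)N1Br
Why: Electrophilic bromination of a resorcinol dimethyl ether goes para to one methoxy group and ortho to the other (C8a'), not between the two methoxy groups (C7'), which is the normal preference of 1,3-dimethoxybenzenes.

Step 11
Reactants: 18 {[(2R,3S)-3-(2-bromo-3,5-dimethoxy-6-methylphenyl)butan-2-yl]oxy}(tert-butyl)dimethylsilane
Product: 22 (3R,4S)-6,8-dimethoxy-3,4,5-trimethylisochroman-1-one, via aryllithium 19 (not isolated), via silyloxy benzoic acid 20 (not isolated), via hydroxy benzoic acid 21 (not isolated)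
Conditions: n-BuLi, THF, −78 °C; CO2; then 3 M HCl, THF, 50 °C
Reagents that add atoms: carbon dioxide O=C=O
Why: Bromine–lithium exchange and carboxylation put the lactone carbonyl on C8a'; acid removes the silyl group and the δ-hydroxy acid closes to the six-membered benzo-lactone, with no bond to either stereocentre broken.

Step 12
Reactants: 22 (3R,4S)-6,8-dimethoxy-3,4,5-trimethylisochroman-1-one
Product: 23 (3R,4S)-6,8-dimethoxy-3,4,5-trimethyl-1-oxoisochromane-7-carbaldehyde
Conditions: Cl2CHOMe, TiCl4, CH2Cl2, −10 → 0 °C; then H2O
Reagents that add atoms: dichloromethyl methyl ether COC(Cl)Cl; water O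
Why: Rieche formylation: C7' is the only unsubstituted ring carbon, is activated by two ortho methoxy groups and a para alkyl group, and lies meta to the lactone carbonyl.

Step 13
Reactants: 14 5-[(2S,3R)-3-(tert-butyldimethylsilyloxy)butan-2-yl]-4-methylcyclohexane-1,3-dione; 23 (3R,4S)-6,8-dimethoxy-3,4,5-trimethyl-1-oxoisochromane-7-carbaldehyde
Product: 25 (3R,4S)-7-({4-[(2S,3R)-3-(tert-butyldimethylsilyloxy)butan-2-yl]-3-methyl-2,6-dioxocyclohexyl}methyl)-6,8-dimethoxy-3,4,5-trimethylisochroman-1-one, via arylidene dione 24 (not isolated)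
Conditions: L-proline (20 mol%), Hantzsch ester (1.2 equiv), CH2Cl2, rt
Reagents that add atoms: none
Why: Organocatalytic three-component reductive alkylation: proline-mediated Knoevenagel condensation occurs at the only doubly activated carbon of 14 (C7), and the very electrophilic arylidene dione 24 is reduced by hydride transfer from the Hantzsch ester before a second dione can add.

Step 14
Reactants: 25 (3R,4S)-7-({4-[(2S,3R)-3-(tert-butyldimethylsilyloxy)butan-2-yl]-3-methyl-2,6-dioxocyclohexyl}methyl)-6,8-dimethoxy-3,4,5-trimethylisochroman-1-one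
Product: 27 (3R,4S)-7-({4-[(2S,3R)-3-(tert-butyldimethylsilyloxy)butan-2-yl]-2,6-dihydroxy-3-methylphenyl}methyl)-6,8-dimethoxy-3,4,5-trimethylisochroman-1-one, via bis(trimethylsilyl) dienol ether 26 (not isolated)
Conditions: Me3SiOTf, Et3N, CH2Cl2, 0 °C; then Pd(OAc)2 (10 mol%), O2 (1 atm), DMSO, 40 °C; then 1 M HCl, THF, rt, 10 min
Reagents that add atoms: none
Why: The Saegusa–Ito dehydrogenation rehearsed in step 8: palladation at the unhindered terminal carbon of the dienol ether (C8a) and β-hydride loss from C4a aromatise ring A, while C7 carries no hydrogen that could be lost into the ring and the lactone has no enolisable position.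

Step 15
Reactants: 27 (3R,4S)-7-({4-[(2S,3R)-3-(tert-butyldimethylsilyloxy)butan-2-yl]-2,6-dihydroxy-3-methylphenyl}methyl)-6,8-dimethoxy-3,4,5-trimethylisochroman-1-one
Product: 28 (3R,4S)-7-({2,6-dihydroxy-4-[(2S,3R)-3-hydroxybutan-2-yl]-3-methylphenyl}methyl)-6,8-dihydroxy-3,4,5-trimethylisochroman-1-one
Conditions: BBr3 (8 equiv), CH2Cl2, −78 → 0 °C; then H2O
Reagents that add atoms: none
Why: Lewis-acid cleavage of aryl methyl ethers; both are doubly ortho-substituted and one is chelated to the lactone carbonyl, so they should fall at or below 0 °C together with the silyl ether, while the ring A phenols are held as electron-poor aryl borates.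

Step 16
Reactants: 28 (3R,4S)-7-({2,6-dihydroxy-4-[(2S,3R)-3-hydroxybutan-2-yl]-3-methylphenyl}methyl)-6,8-dihydroxy-3,4,5-trimethylisochroman-1-one
Product: 30 dicitrinone G [(3R,4S)-6,8-dihydroxy-7-{[(3R,4S)-6-hydroxy-3,4,5-trimethyl-8-oxo-4,8-dihydro-3H-isochromen-7-yl]methyl}-3,4,5-trimethylisochroman-1-one], via ethoxy acetal 29 (not isolated)
Conditions: HC(OEt)3, CF3CO2H, CH2Cl2, 0 °C → rt; then H2O
Reagents that add atoms: triethyl orthoformate CCOC(OCC)OCC
Why: Oxa-Pictet–Spengler formylation–cyclisation as in the classical citrinin ring closure: the carbinol is exchanged onto the orthoester, the dialkoxycarbenium ion attacks C8a (the only C–H of ring A, para to the C6 hydroxyl), and loss of ethanol from acetal 29 gives the quinone methide; ring C has no free position and the stereocentres are untouched.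

## Compound list

1 | methyl (R)-3-hydroxybutanoate | C[C@@H](O)CC(=O)OC | starting material
2 | methyl (2R,3R)-3-hydroxy-2-methylbutanoate | O[C@H](C)[C@H](C(=O)OC)C | intermediate
3 | methyl (2R,3R)-3-(tert-butyldimethylsilyloxy)-2-methylbutanoate | CC(C)(C)[Si](C)(C)O[C@H](C)[C@H](C(=O)OC)C | intermediate
4 | 1-(triphenylphosphoranylidene)propan-2-one | CC(=O)C=P(c1ccccc1)(c1ccccc1)c1ccccc1 | starting material
5 | (2R,3R)-3-(tert-butyldimethylsilyloxy)-2-methylbutanal | CC(C)(C)[Si](C)(C)O[C@H](C)[C@H](C=O)C | intermediate (not isolated)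
6 | (3E,5S,6R)-6-(tert-butyldimethylsilyloxy)-5-methylhept-3-en-2-one | CC(C)(C)[Si](C)(C)O[C@H](C)[C@H](/C=C/C(C)=O)C | intermediate
7 | dimethyl malonate | COC(=O)CC(=O)OC | starting material
8 | dimethyl 2-[(5S,6R)-6-(tert-butyldimethylsilyloxy)-5-methyl-2-oxoheptan-4-yl]propanedioate (C4 epimers) | CC(C)(C)[Si](C)(C)O[C@H](C)[C@H](C(CC(C)=O)C(C(=O)OC)C(=O)OC)C | intermediate (not isolated)
9 | methyl 6-[(2S,3R)-3-(tert-butyldimethylsilyloxy)butan-2-yl]-2,4-dioxocyclohexane-1-carboxylate (ring epimers, enol forms) | CC(C)(C)[Si](C)(C)O[C@H](C)[C@H](C1CC(=O)CC(=O)C1C(=O)OC)C | intermediate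
10 | 6-[(2S,3R)-3-(tert-butyldimethylsilyloxy)butan-2-yl]-2,4-dioxocyclohexane-1-carboxylic acid | CC(C)(C)[Si](C)(C)O[C@H](C)[C@H](C1CC(=O)CC(=O)C1C(=O)O)C | intermediate (not isolated)
11 | 5-[(2S,3R)-3-(tert-butyldimethylsilyloxy)butan-2-yl]cyclohexane-1,3-dione | CC(C)(C)[Si](C)(C)O[C@H](C)[C@H](C1CC(=O)CC(=O)C1)C | intermediate
12 | 5-[(2S,3R)-3-(tert-butyldimethylsilyloxy)butan-2-yl]-3-methoxycyclohex-2-en-1-one (C5 epimers) | CC(C)(C)[Si](C)(C)O[C@H](C)[C@H](C1CC(=O)C=C(OC)C1)C | intermediate
13 | 5-[(2S,3R)-3-(tert-butyldimethylsilyloxy)butan-2-yl]-3-methoxy-6-methylcyclohex-2-en-1-one (ring epimers) | CC(C)(C)[Si](C)(C)O[C@H](C)[C@H](C1CC(OC)=CC(=O)C1C)C | intermediate (not isolated)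
14 | 5-[(2S,3R)-3-(tert-butyldimethylsilyloxy)butan-2-yl]-4-methylcyclohexane-1,3-dione (ring epimers, enol forms) | CC(C)(C)[Si](C)(C)O[C@H](C)[C@H](C1CC(=O)CC(=O)C1C)C | intermediate
15 | 5-[(2S,3R)-3-(tert-butyldimethylsilyloxy)butan-2-yl]-6-methyl-1,3-bis(trimethylsilyloxy)cyclohexa-1,3-diene (one regioisomer drawn) | CC(C)(C)[Si](C)(C)O[C@H](C)[C@H](C1C=C(O[Si](C)(C)C)C=C(O[Si](C)(C)C)C1C)C | intermediate (not isolated)
16 | 5-[(2S,3R)-3-(tert-butyldimethylsilyloxy)butan-2-yl]-4-methylbenzene-1,3-diol | CC(C)(C)[Si](C)(C)O[C@H](C)[C@H](c1cc(O)cc(O)c1C)C | intermediate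
17 | tert-butyl{[(2R,3S)-3-(3,5-dimethoxy-2-methylphenyl)butan-2-yl]oxy}dimethylsilane | CC(C)(C)[Si](C)(C)O[C@H](C)[C@H](c1cc(OC)cc(OC)c1C)C | intermediate
18 | {[(2R,3S)-3-(2-bromo-3,5-dimethoxy-6-methylphenyl)butan-2-yl]oxy}(tert-butyl)dimethylsilane | CC(C)(C)[Si](C)(C)O[C@H](C)[C@H](c1c(Br)c(OC)cc(OC)c1C)C | intermediate
19 | {2-[(2S,3R)-3-(tert-butyldimethylsilyloxy)butan-2-yl]-4,6-dimethoxy-3-methylphenyl}lithium | CC(C)(C)[Si](C)(C)O[C@H](C)[C@H](c1c([Li])c(OC)cc(OC)c1C)C | intermediate (not isolated)
20 | 2-[(2S,3R)-3-(tert-butyldimethylsilyloxy)butan-2-yl]-4,6-dimethoxy-3-methylbenzoic acid | CC(C)(C)[Si](C)(C)O[C@H](C)[C@H](c1c(C(=O)O)c(OC)cc(OC)c1C)C | intermediate (not isolated)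
21 | 2-[(2S,3R)-3-hydroxybutan-2-yl]-4,6-dimethoxy-3-methylbenzoic acid | O[C@H](C)[C@H](c1c(C(=O)O)c(OC)cc(OC)c1C)C | intermediate (not isolated)
22 | (3R,4S)-6,8-dimethoxy-3,4,5-trimethylisochroman-1-one | COc1cc(OC)c(C)c2c1C(=O)O[C@H](C)[C@H]2C | intermediate
23 | (3R,4S)-6,8-dimethoxy-3,4,5-trimethyl-1-oxoisochromane-7-carbaldehyde | COc1c(C=O)c(OC)c(C)c2c1C(=O)O[C@H](C)[C@H]2C | intermediate
24 | (3R,4S)-7-({4-[(2S,3R)-3-(tert-butyldimethylsilyloxy)butan-2-yl]-3-methyl-2,6-dioxocyclohexylidene}methyl)-6,8-dimethoxy-3,4,5-trimethylisochroman-1-one | CC(C)(C)[Si](C)(C)O[C@H](C)[C@H](C1CC(=O)C(=Cc2c(OC)c(C)c3c(c2OC)C(=O)O[C@H](C)[C@H]3C)C(=O)C1C)C | intermediate (not isolated)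
25 | (3R,4S)-7-({4-[(2S,3R)-3-(tert-butyldimethylsilyloxy)butan-2-yl]-3-methyl-2,6-dioxocyclohexyl}methyl)-6,8-dimethoxy-3,4,5-trimethylisochroman-1-one (ring A epimers, enol forms) | CC(C)(C)[Si](C)(C)O[C@H](C)[C@H](C1CC(=O)C(Cc2c(OC)c(C)c3c(c2OC)C(=O)O[C@H](C)[C@H]3C)C(=O)C1C)C | intermediate
26 | (3R,4S)-7-({4-[(2S,3R)-3-(tert-butyldimethylsilyloxy)butan-2-yl]-3-methyl-2,6-bis(trimethylsilyloxy)cyclohexa-1,5-dien-1-yl}methyl)-6,8-dimethoxy-3,4,5-trimethylisochroman-1-one (one regioisomer drawn) | CC(C)(C)[Si](C)(C)O[C@H](C)[C@H](C1C=C(O[Si](C)(C)C)C(Cc2c(OC)c(C)c3c(c2OC)C(=O)O[C@H](C)[C@H]3C)=C(O[Si](C)(C)C)C1C)C | intermediate (not isolated)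
27 | (3R,4S)-7-({4-[(2S,3R)-3-(tert-butyldimethylsilyloxy)butan-2-yl]-2,6-dihydroxy-3-methylphenyl}methyl)-6,8-dimethoxy-3,4,5-trimethylisochroman-1-one | CC(C)(C)[Si](C)(C)O[C@H](C)[C@H](c1cc(O)c(Cc2c(OC)c(C)c3c(c2OC)C(=O)O[C@H](C)[C@H]3C)c(O)c1C)C | intermediate
28 | (3R,4S)-7-({2,6-dihydroxy-4-[(2S,3R)-3-hydroxybutan-2-yl]-3-methylphenyl}methyl)-6,8-dihydroxy-3,4,5-trimethylisochroman-1-one | O[C@H](C)[C@H](c1cc(O)c(Cc2c(O)c(C)c3c(c2O)C(=O)O[C@H](C)[C@H]3C)c(O)c1C)C | intermediate
29 | (3R,4S)-7-{[(3R,4S)-1-ethoxy-6,8-dihydroxy-3,4,5-trimethylisochroman-7-yl]methyl}-6,8-dihydroxy-3,4,5-trimethylisochroman-1-one (C1 epimers) | CCOC1O[C@H](C)[C@H](c2c1c(O)c(Cc3c(O)c(C)c4c(c3O)C(=O)O[C@H](C)[C@H]4C)c(O)c2C)C | intermediate (not isolated)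
30 | dicitrinone G, (3R,4S)-6,8-dihydroxy-7-{[(3R,4S)-6-hydroxy-3,4,5-trimethyl-8-oxo-4,8-dihydro-3H-isochromen-7-yl]methyl}-3,4,5-trimethylisochroman-1-one | CC1=C2C(=CO[C@H](C)[C@H]2C)C(=O)C(Cc2c(O)c(C)c3c(c2O)C(=O)O[C@H](C)[C@H]3C)=C1O | target

## Step count and least certain steps

Total: 16 steps. Longest linear sequence: 16 steps (1 → 14 → 23 → 25 → 30). Dione 14 is used twice, once as the precursor of aldehyde 23 and once as its coupling partner, so no second chiral starting material is needed.

**Step 4 (key step).** Most likely failure: γ-deprotonation of 6 running ahead of conjugate addition at the branched β-carbon, with epimerisation of C5 or vinylogous loss of the silyloxy group.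
Fallback, from 3, back at 9: reduction of 3 as in step 3 and olefination with methyl (triphenylphosphoranylidene)acetate would give methyl (2E,4S,5R)-5-(tert-butyldimethylsilyloxy)-4-methylhex-2-enoate F1, a far weaker carbon acid at its γ-position. Methyl acetoacetate with NaOMe in refluxing MeOH would then add through its central carbon, and the acetyl enolate would close onto the enoate ester. This complementary Michael–Claisen annulation forms the other pair of ring bonds and ends in the same keto ester 9.

**Step 14.** Most likely failure: incomplete silyl dienol ether formation on the crowded ring, palladation at C7 followed by hydride loss from the bridge methylene (dehydrogenation towards the arylidene dione), or over-oxidation of the electron-rich product.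
Fallback, from 17 and 23, back at 28: lithiation of 17 between its methoxy groups (n-BuLi, THF, 0 °C) and addition to aldehyde 23 at −78 °C would give (3R,4S)-7-[{4-[(2S,3R)-3-(tert-butyldimethylsilyloxy)butan-2-yl]-2,6-dimethoxy-3-methylphenyl}(hydroxy)methyl]-6,8-dimethoxy-3,4,5-trimethylisochroman-1-one F2. Ionic hydrogenation (Et3SiH, CF3CO2H, CH2Cl2, −20 °C) would give (3R,4S)-7-({4-[(2S,3R)-3-(tert-butyldimethylsilyloxy)butan-2-yl]-2,6-dimethoxy-3-methylphenyl}methyl)-6,8-dimethoxy-3,4,5-trimethylisochroman-1-one F3. The BBr3 conditions of step 15 would then cleave four methyl ethers and the silyl ether to give 28. This gives up the late dehydrogenation; the bridge is made by directed metalation of an already aromatic ring A.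

**Step 15.** Most likely failure: ionisation of the borylated secondary carbinol with participation of ring A (bromide formation or scrambling of the threo pair), or opening of lactone D by bromide.
Fallback, from 23, back at 28: BBr3 applied to 23, where the carbinol oxygen is acylated within the lactone, would give (3R,4S)-6,8-dihydroxy-3,4,5-trimethyl-1-oxoisochromane-7-carbaldehyde F4. Benzylation (BnBr, K2CO3, DMF) would give (3R,4S)-6,8-bis(benzyloxy)-3,4,5-trimethyl-1-oxoisochromane-7-carbaldehyde F5. Steps 13 and 14 run with F5 in place of 23 would give (3R,4S)-6,8-bis(benzyloxy)-7-({4-[(2S,3R)-3-(tert-butyldimethylsilyloxy)butan-2-yl]-3-methyl-2,6-dioxocyclohexyl}methyl)-3,4,5-trimethylisochroman-1-one F6 and then (3R,4S)-6,8-bis(benzyloxy)-7-({4-[(2S,3R)-3-(tert-butyldimethylsilyloxy)butan-2-yl]-2,6-dihydroxy-3-methylphenyl}methyl)-3,4,5-trimethylisochroman-1-one F7. Hydrogenolysis over Pd/C in methanolic HCl would remove the benzyl and silyl groups and give 28 without a Lewis acid near the free carbinol.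

**Step 13.** Most likely failure: slow condensation of the doubly ortho-substituted aldehyde, or addition of a second dione to 24 before hydride transfer.
Fallback, from 23 and 14, back at 25: NaBH4 (MeOH/THF, 0 °C) would reduce 23 to (3R,4S)-7-(hydroxymethyl)-6,8-dimethoxy-3,4,5-trimethylisochroman-1-one F8. PBr3 (CH2Cl2, 0 °C) would give (3R,4S)-7-(bromomethyl)-6,8-dimethoxy-3,4,5-trimethylisochroman-1-one F9. The potassium enolate of 14 (K2CO3, aqueous dioxane, a medium that favours carbon over oxygen alkylation) would be benzylated at C7 to give 25.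

**Step 10.** Most likely failure: poor regioselectivity next to the branched side chain, with bromination between the methoxy groups or twofold bromination.
Fallback, from 17, back at 22: HCl in MeOH would remove the silyl group to give (2R,3S)-3-(3,5-dimethoxy-2-methylphenyl)butan-2-ol F10. Trimethyl orthoformate with BF3·OEt2 would close (3R,4S)-1,6,8-trimethoxy-3,4,5-trimethylisochromane F11 through the tether, which can reach only C8a'. Oxidation of the cyclic acetal (CrO3, H2SO4, acetone, 0 °C) would give lactone 22.

## Further compounds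

F1 | step 4 | methyl (2E,4S,5R)-5-(tert-butyldimethylsilyloxy)-4-methylhex-2-enoate | CC(C)(C)[Si](C)(C)O[C@H](C)[C@H](/C=C/C(=O)OC)C
F2 | step 14 | (3R,4S)-7-[{4-[(2S,3R)-3-(tert-butyldimethylsilyloxy)butan-2-yl]-2,6-dimethoxy-3-methylphenyl}(hydroxy)methyl]-6,8-dimethoxy-3,4,5-trimethylisochroman-1-one (carbinol epimers) | CC(C)(C)[Si](C)(C)O[C@H](C)[C@H](c1cc(OC)c(C(O)c2c(OC)c(C)c3c(c2OC)C(=O)O[C@H](C)[C@H]3C)c(OC)c1C)C
F3 | step 14 | (3R,4S)-7-({4-[(2S,3R)-3-(tert-butyldimethylsilyloxy)butan-2-yl]-2,6-dimethoxy-3-methylphenyl}methyl)-6,8-dimethoxy-3,4,5-trimethylisochroman-1-one | CC(C)(C)[Si](C)(C)O[C@H](C)[C@H](c1cc(OC)c(Cc2c(OC)c(C)c3c(c2OC)C(=O)O[C@H](C)[C@H]3C)c(OC)c1C)C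
F4 | step 15 | (3R,4S)-6,8-dihydroxy-3,4,5-trimethyl-1-oxoisochromane-7-carbaldehyde | Oc1c(C=O)c(O)c(C)c2c1C(=O)O[C@H](C)[C@H]2C
F5 | step 15 | (3R,4S)-6,8-bis(benzyloxy)-3,4,5-trimethyl-1-oxoisochromane-7-carbaldehyde | O=Cc1c(OCc2ccccc2)c(C)c2c(c1OCc1ccccc1)C(=O)O[C@H](C)[C@H]2C
F6 | step 15 | (3R,4S)-6,8-bis(benzyloxy)-7-({4-[(2S,3R)-3-(tert-butyldimethylsilyloxy)butan-2-yl]-3-methyl-2,6-dioxocyclohexyl}methyl)-3,4,5-trimethylisochroman-1-one | CC(C)(C)[Si](C)(C)O[C@H](C)[C@H](C1CC(=O)C(Cc2c(OCc3ccccc3)c(C)c3c(c2OCc2ccccc2)C(=O)O[C@H](C)[C@H]3C)C(=O)C1C)C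
F7 | step 15 | (3R,4S)-6,8-bis(benzyloxy)-7-({4-[(2S,3R)-3-(tert-butyldimethylsilyloxy)butan-2-yl]-2,6-dihydroxy-3-methylphenyl}methyl)-3,4,5-trimethylisochroman-1-one | CC(C)(C)[Si](C)(C)O[C@H](C)[C@H](c1cc(O)c(Cc2c(OCc3ccccc3)c(C)c3c(c2OCc2ccccc2)C(=O)O[C@H](C)[C@H]3C)c(O)c1C)C
F8 | step 13 | (3R,4S)-7-(hydroxymethyl)-6,8-dimethoxy-3,4,5-trimethylisochroman-1-one | OCc1c(OC)c(C)c2c(c1OC)C(=O)O[C@H](C)[C@H]2C
F9 | step 13 | (3R,4S)-7-(bromomethyl)-6,8-dimethoxy-3,4,5-trimethylisochroman-1-one | BrCc1c(OC)c(C)c2c(c1OC)C(=O)O[C@H](C)[C@H]2C
F10 | step 10 | (2R,3S)-3-(3,5-dimethoxy-2-methylphenyl)butan-2-ol | O[C@H](C)[C@H](c1cc(OC)cc(OC)c1C)C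
F11 | step 10 | (3R,4S)-1,6,8-trimethoxy-3,4,5-trimethylisochromane (C1 epimers) | COC1O[C@H](C)[C@H](c2c1c(OC)cc(OC)c2C)C
A1 | alternative 1 | methyl 6-[(2S,3R)-3-(tert-butyldimethylsilyloxy)butan-2-yl]-3-({4-[(2S,3R)-3-(tert-butyldimethylsilyloxy)butan-2-yl]-2,6-dimethoxy-3-methylphenyl}methyl)-2,4-dihydroxy-5-methylbenzoate | CC(C)(C)[Si](C)(C)O[C@H](C)[C@H](c1c(C)c(O)c(Cc2c(OC)c(C)c([C@H](C)[C@@H](C)O[Si](C)(C)C(C)(C)C)cc2OC)c(O)c1C(=O)OC)C
A2 | alternative 1 | 6-[(6R,7R)-7-(tert-butyldimethylsilyloxy)-1-{4-[(2S,3R)-3-(tert-butyldimethylsilyloxy)butan-2-yl]-2,6-dimethoxy-3-methylphenyl}-4,6-dimethyl-3,5-dioxooctan-2-yl]-2,2-dimethyl-4H-1,3-dioxin-4-one (C2 and C4 of the chain undefined) | CC(C)(C)[Si](C)(C)O[C@H](C)[C@H](C(=O)C(C)C(=O)C(Cc1c(OC)c(C)c(cc1OC)[C@H](C)[C@@H](C)O[Si](C)(C)C(C)(C)C)C1=CC(=O)OC(C)(C)O1)C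
A3 | alternative 2 | (3R,4S)-6,8-dimethoxy-3,4,5-trimethylisochroman-1-one | c1c(OC)c(C)c2c(c1OC)C(=O)O[C@H](C)[C@H]2C
A4 | alternative 2 | (2R,3R)-5,7-dimethoxy-2,3,4-trimethyl-2,3-dihydro-1H-inden-1-one | COc1cc(OC)c(C)c2c1C(=O)[C@H](C)[C@H]2C
A5 | alternative 3 | (3R,4S)-7-({4-[(2S,3R)-3-(tert-butyldimethylsilyloxy)butan-2-yl]-6-ethoxy-2-hydroxy-3-methylphenyl}methyl)-6,8-dimethoxy-3,4,5-trimethylisochroman-1-one | CC(C)(C)[Si](C)(C)O[C@H](C)[C@H](c1cc(OCC)c(Cc2c(OC)c(C)c3c(c2OC)C(=O)O[C@H](C)[C@H]3C)c(O)c1C)C
A6 | alternative 3 | (5S,6R)-6-(tert-butyldimethylsilyloxy)-2-diazo-5-methyl-4-methylideneheptan-3-one | CC(C)(C)[Si](C)(C)O[C@H](C)[C@H](C(=C)C(=O)C(C)=[N+]=[N-])C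
A7 | alternative 3 | (3R,4S)-7-(3-ethoxyprop-2-yn-1-yl)-6,8-dimethoxy-3,4,5-trimethylisochroman-1-one | CCOC#CCc1c(OC)c(C)c2c(c1OC)C(=O)O[C@H](C)[C@H]2C
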